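Everything rests on cutting the bond between C1 of the guaiacyl ring and the benzylic carbinol carbon C7. In the key step a 4-silyloxy-3-methoxyphenyl Grignard reagent adds to an (S)-configured α-aryloxy aldehyde that already holds C7–C9 and the complete syringate ring. One operation therefore finishes the carbon skeleton and sets C7. The step exploits the C8 ether oxygen, which the two flanking methoxy groups of the syringate ring twist out of conjugation. Together with the C7 carbonyl oxygen it clamps Mg(II) in a five-membered Cram chelate, and C8 then dictates the threo (7S,8S) pair. A bulky TIPS group on O9 blocks the rival six-membered chelate. Only a one-pot deprotection follows.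

Key step: step 5

Remark: neolignan locants are used (C7 = benzylic carbinol carbon, C8 = carbon bearing the aryl ether, C9 = CH2OH carbon, O7–O9 their oxygens). Compounds 1, 3 and 7 are taken to be commercial.

Step 1
Reactants: 1 (S)-but-3-ene-1,2-diol
Product: 2 (2S)-1-[(triisopropylsilyl)oxy]but-3-en-2-ol
Conditions: TIPSCl (1.05 equiv), imidazole, DMF, 0 °C → rt
Reagents that add atoms: triisopropylsilyl chloride, CC(C)[Si](Cl)(C(C)C)C(C)C
Why: Chemoselective O-silylation: the bulky TIPSCl takes the unhindered primary hydroxyl much faster than the secondary allylic one, and the stereocentre is not touched.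

Step 2
Reactants: 2 (2S)-1-[(triisopropylsilyl)oxy]but-3-en-2-ol; 3 methyl syringate
Product: 4 methyl 3,5-dimethoxy-4-({(2R)-1-[(triisopropylsilyl)oxy]but-3-en-2-yl}oxy)benzoate
Conditions: DIAD, PPh3, THF, 0 °C → rt
Reagents that add atoms: none
Why: Mitsunobu etherification: the phenol of 3, acidified by its para ester, displaces the oxyphosphonium salt of 2 by SN2 with inversion, which turns the (S)-carbinol into the C8–O aryl ether with the spatial arrangement of the target (the descriptor is R here only because vinyl ranks below CH2OSi).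

Step 3
Reactants: 4 methyl 3,5-dimethoxy-4-({(2R)-1-[(triisopropylsilyl)oxy]but-3-en-2-yl}oxy)benzoate
Product: 6 methyl 3,5-dimethoxy-4-({(2S)-1-oxo-3-[(triisopropylsilyl)oxy]propan-2-yl}oxy)benzoate, via secondary ozonide 5 (not isolated)
Conditions: O3, CH2Cl2, −78 °C (Sudan Red 7B end point); then PPh3, −78 °C → rt; short silica plug, used at once
Reagents that add atoms: ozone, [O-][O+]=O
Why: Ozonolysis (Criegee mechanism) with reductive work-up cleaves the only C=C bond under neutral, non-enolising conditions, so C7 appears as the aldehyde while C8 keeps its configuration, and the ester-deactivated arene reacts far more slowly than the terminal alkene.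

Step 4
Reactants: 7 4-bromo-2-methoxyphenol
Product: 8 (4-bromo-2-methoxyphenoxy)triisopropylsilane
Conditions: TIPSCl, imidazole, DMF, rt
Reagents that add atoms: triisopropylsilyl chloride, CC(C)[Si](Cl)(C(C)C)C(C)C
Why: Standard phenol O-silylation; the aryl TIPS ether survives magnesium insertion and falls later to fluoride together with the O9 silyl ether.

Step 5
Reactants: 6 methyl 3,5-dimethoxy-4-({(2S)-1-oxo-3-[(triisopropylsilyl)oxy]propan-2-yl}oxy)benzoate; 8 (4-bromo-2-methoxyphenoxy)triisopropylsilane
Product: 10 methyl 4-({(1S,2S)-1-hydroxy-1-{3-methoxy-4-[(triisopropylsilyl)oxy]phenyl}-3-[(triisopropylsilyl)oxy]propan-2-yl}oxy)-3,5-dimethoxybenzoate, via arylmagnesium bromide 9 (not isolated)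
Conditions: 8, Mg, Et2O, reflux; then added (1.3 equiv) to 6 + MgBr2·OEt2 (3 equiv), CH2Cl2, −78 °C; aqueous work-up
Reagents that add atoms: none
Why: MgBr2 ties the C7 carbonyl oxygen and the C8 ether oxygen of 6, backed by one adjacent OMe of the syringate ring, into a five-membered Cram chelate that freezes the C7–C8 rotamer, and the aryl group of 9 is then transferred to the carbonyl carbon in a polar 1,2-addition. The closest known reaction type is the chelation-controlled Grignard addition to MgBr2-precomplexed α-alkoxy aldehydes, which gives syn-1,2-dioxygenated products. No ring of the product is closed; the chelate ring is temporary and falls apart on work-up. The one new stereocentre, C7, is controlled by C8: in the chelate of the (S)-aldehyde the CH2OTIPS arm shields the Re face, so attack on the Si face gives (7S) and hence the threo (7S,8S) pair. The step needs facial selectivity, secured by the non-coordinating solvent, the excess of MgBr2 and the bulky, weakly basic O9–TIPS ether that cannot form the rival six-membered O7/O9 chelate leading to the erythro isomer, and chemoselectivity for the aldehyde over the methyl benzoate, secured by −78 °C and the electron-rich, sluggish ester. The low temperature and the modest basicity of an aryl Grignard reagent should also keep the acidic C8–H from being removed, so C8 is not scrambled.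

Step 6
Reactants: 10 methyl 4-({(1S,2S)-1-hydroxy-1-{3-methoxy-4-[(triisopropylsilyl)oxy]phenyl}-3-[(triisopropylsilyl)oxy]propan-2-yl}oxy)-3,5-dimethoxybenzoate
Product: 12 4-{[(1S,2S)-1,3-dihydroxy-1-(4-hydroxy-3-methoxyphenyl)propan-2-yl]oxy}-3,5-dimethoxybenzoic acid, via desilylated methyl ester 11 (not isolated)
Conditions: TBAF (2.5 equiv), THF, 0 °C → rt; then LiOH, H2O/MeOH, rt; 1 M HCl to pH 4, 0 °C
Reagents that add atoms: lithium hydroxide, [Li+].[OH-]
Why: Fluoride-mediated desilylation of both TIPS ethers is followed in the same flask by BAc2 saponification of the methyl ester; neither reaction touches C7 or C8, and room temperature plus cold, mild acidification avoid quinone methide formation from the p-hydroxybenzyl alcohol.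

Compound list
1 | (S)-but-3-ene-1,2-diol | C=C[C@@H](CO)O | starting material
2 | (2S)-1-[(triisopropylsilyl)oxy]but-3-en-2-ol | C=C[C@@H](CO[Si](C(C)C)(C(C)C)C(C)C)O | intermediate
3 | methyl syringate (methyl 4-hydroxy-3,5-dimethoxybenzoate) | COC(=O)c1cc(OC)c(O)c(OC)c1 | starting material
4 | methyl 3,5-dimethoxy-4-({(2R)-1-[(triisopropylsilyl)oxy]but-3-en-2-yl}oxy)benzoate | C=C[C@H](CO[Si](C(C)C)(C(C)C)C(C)C)Oc1c(OC)cc(C(=O)OC)cc1OC | intermediate
5 | secondary ozonide of 4: methyl 3,5-dimethoxy-4-({(1S)-1-(1,2,4-trioxolan-3-yl)-2-[(triisopropylsilyl)oxy]ethyl}oxy)benzoate, ozonide carbon unassigned | C1OC(OO1)[C@H](CO[Si](C(C)C)(C(C)C)C(C)C)Oc2c(OC)cc(C(=O)OC)cc2OC | intermediate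
6 | methyl 3,5-dimethoxy-4-({(2S)-1-oxo-3-[(triisopropylsilyl)oxy]propan-2-yl}oxy)benzoate | O=C[C@H](CO[Si](C(C)C)(C(C)C)C(C)C)Oc1c(OC)cc(C(=O)OC)cc1OC | intermediate
7 | 4-bromo-2-methoxyphenol | COc1cc(Br)ccc1O | starting material
8 | (4-bromo-2-methoxyphenoxy)triisopropylsilane | COc1cc(Br)ccc1O[Si](C(C)C)(C(C)C)C(C)C | intermediate
9 | {3-methoxy-4-[(triisopropylsilyl)oxy]phenyl}magnesium bromide | COc1cc([Mg]Br)ccc1O[Si](C(C)C)(C(C)C)C(C)C | intermediate
10 | methyl 4-({(1S,2S)-1-hydroxy-1-{3-methoxy-4-[(triisopropylsilyl)oxy]phenyl}-3-[(triisopropylsilyl)oxy]propan-2-yl}oxy)-3,5-dimethoxybenzoate (threo) | COc1cc([C@H](O)[C@H](CO[Si](C(C)C)(C(C)C)C(C)C)Oc2c(OC)cc(C(=O)OC)cc2OC)ccc1O[Si](C(C)C)(C(C)C)C(C)C | intermediate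
11 | methyl 4-{[(1S,2S)-1,3-dihydroxy-1-(4-hydroxy-3-methoxyphenyl)propan-2-yl]oxy}-3,5-dimethoxybenzoate | COc1cc([C@H](O)[C@H](CO)Oc2c(OC)cc(C(=O)OC)cc2OC)ccc1O | intermediate
12 | 4-{[(1S,2S)-1,3-dihydroxy-1-(4-hydroxy-3-methoxyphenyl)propan-2-yl]oxy}-3,5-dimethoxybenzoic acid | COc1cc([C@H](O)[C@H](CO)Oc2c(OC)cc(C(=O)O)cc2OC)ccc1O | target

Total step count: 6. Longest linear sequence: 5 steps (steps 1, 2, 3, 5, 6).

Steps most likely to fail

Step 5. Facial selectivity may be poor, because open polar Felkin–Anh or Cornforth attack, which leads to the erythro series, can compete if the aryl ether oxygen binds magnesium too weakly.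
- The fallback sets out from 6 and 8 and comes back at 10.
- The addition is run with 9 in THF without MgBr2·OEt2 and without regard to selectivity.
- The mixture of 10 and its C7 epimer, the erythro (1R,2S)-alcohol F1, is oxidised with Dess–Martin periodinane to the (S)-aryl ketone F2.
- L-Selectride (THF, −78 °C) then delivers hydride anti to the C8–O bond under polar Felkin–Anh control. For the ketone this leads to the threo alcohol 10.
- C7 is thus set by C–H instead of C–C bond formation.

Step 2. Displacement at a hindered allylic carbinol by a 2,6-disubstituted phenol may be slow. It may also leak into SN2′ attack, with partial loss of configurational purity.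
- The fallback sets out from 3 and comes back at 6.
- Commercial (R)-3-(benzyloxy)propane-1,2-diol is silylated at its primary hydroxyl (TIPSCl, imidazole) to the saturated carbinol (S)-1-(benzyloxy)-3-[(triisopropylsilyl)oxy]propan-2-ol F3, for which SN2′ is impossible.
- Mitsunobu coupling with 3 should give the benzyl-protected (R)-aryl ether F4.
- Hydrogenolysis (H2, Pd/C, EtOAc) should give the (R)-primary alcohol F5.
- Dess–Martin oxidation then gives aldehyde 6.

Step 3. Ozone may over-oxidise the alkoxy-substituted ring. The aldehyde may also epimerise at C8 or lose the β-silyloxy group while the phosphine oxide is being removed.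
- The fallback sets out from 4 and comes back at 6.
- Upjohn dihydroxylation (cat. OsO4, NMO, acetone/H2O) gives the vicinal diol F6 as an inconsequential mixture at the new carbinol carbon.
- Glycol cleavage with silica-supported NaIO4 in CH2Cl2 gives 6 after filtration only, without ozone, phosphine oxide or chromatography.

Further compounds
F1 | step 5 | methyl 4-({(1R,2S)-1-hydroxy-1-{3-methoxy-4-[(triisopropylsilyl)oxy]phenyl}-3-[(triisopropylsilyl)oxy]propan-2-yl}oxy)-3,5-dimethoxybenzoate (erythro) | COc1cc([C@@H](O)[C@H](CO[Si](C(C)C)(C(C)C)C(C)C)Oc2c(OC)cc(C(=O)OC)cc2OC)ccc1O[Si](C(C)C)(C(C)C)C(C)C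
F2 | step 5 | methyl 3,5-dimethoxy-4-({(2S)-1-{3-methoxy-4-[(triisopropylsilyl)oxy]phenyl}-1-oxo-3-[(triisopropylsilyl)oxy]propan-2-yl}oxy)benzoate | COc1cc(C(=O)[C@H](CO[Si](C(C)C)(C(C)C)C(C)C)Oc2c(OC)cc(C(=O)OC)cc2OC)ccc1O[Si](C(C)C)(C(C)C)C(C)C
F3 | step 2 | (S)-1-(benzyloxy)-3-[(triisopropylsilyl)oxy]propan-2-ol | c1ccccc1COC[C@@H](CO[Si](C(C)C)(C(C)C)C(C)C)O
F4 | step 2 | methyl 4-({(2R)-1-(benzyloxy)-3-[(triisopropylsilyl)oxy]propan-2-yl}oxy)-3,5-dimethoxybenzoate | c1ccccc1COC[C@H](CO[Si](C(C)C)(C(C)C)C(C)C)Oc2c(OC)cc(C(=O)OC)cc2OC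
F5 | step 2 | methyl 4-({(2R)-1-hydroxy-3-[(triisopropylsilyl)oxy]propan-2-yl}oxy)-3,5-dimethoxybenzoate | OC[C@H](CO[Si](C(C)C)(C(C)C)C(C)C)Oc1c(OC)cc(C(=O)OC)cc1OC
F6 | step 3 | methyl 4-({(2S)-3,4-dihydroxy-1-[(triisopropylsilyl)oxy]butan-2-yl}oxy)-3,5-dimethoxybenzoate (mixture at C3) | OCC(O)[C@H](CO[Si](C(C)C)(C(C)C)C(C)C)Oc1c(OC)cc(C(=O)OC)cc1OC
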